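**Remark on the chemistry (assumption).** Ring A is the tetrahydrofuran (O1, C2–C5), ring B the aryl on C2, ring C the aryl on C5, rings D and E the 3,4-dimethoxyphenyl ends of the chains on ring B and ring C. C7/C8 and C7′/C8′ are the carbinol and methyl-bearing carbons of those chains. The labels C2–C5 are kept for the open-chain intermediates. 3,4-Dimethoxyphenylmagnesium bromide (18) and both methyl lactates are taken as purchasable.

## Structural features

The target is a dineolignan built on a 2,5-diaryl-3,4-dimethyltetrahydrofuran (ring A). Each of its two guaiacyl rings (ring B on C2, ring C on C5) carries, on the oxygen para to ring A, a 1-(3,4-dimethoxyphenyl)-1-hydroxypropan-2-yl chain. Ring A holds four contiguous stereocentres, (2S,3S,4S,5R): the C2 aryl is trans to the C3 methyl, the two methyls are trans, and the C4 methyl is cis to the C5 aryl, so the aryls are cis and the ring has no symmetry. Each chain adds two adjacent centres: erythro (7R,8S) on ring B and threo (7′R,8′R) on ring C, so both carbinols are R while the two C8 centres are opposite. The fragile sites are the four benzylic C–O bonds on electron-rich rings (C2, C5, C7, C7′), which ionise in acid and are open to hydrogenolysis, and the aryl ketone precursors of the chains, which can epimerise at C8. The real difficulty is differentiation: two almost identical phenols must receive diastereomeric chains on a ring whose halves differ in a single relative configuration, and the open-chain triad C5/C4/C3 must be set before the ring exists. The key step uses the fact that C2 of ring A is benzylic and para to the phenolic oxygen of ring B. Two-electron oxidation of that phenol turns C2 into the exocyclic carbon of a p-quinone methide, five atoms away from the C5 hydroxyl oxygen that becomes O1.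

## Logic of the disconnections

**29 ⇒ 28.** The C7′–H bond of the threo chain is cut, taking the last carbinol back to an aryl ketone. A ketone at C7′ is what makes C8′ reactive enough to be attached by substitution, and the cut removes one stereocentre. The forward step must give 7′R next to the fixed 8′R centre without chelation, in the presence of the free C7 hydroxyl and the acid-labile ring A.

**28 ⇒ 23 + 27.** The aryl O–C8′ bond is cut. This splits off the whole ring E chain as a three-carbon electrophile and leaves the ring C phenol as the nucleophile, so the route becomes convergent and C8′ comes from the chiral pool. The forward step must be a clean SN2 inversion next to a ketone, with a base too weak to enolise either partner or to alkylate the C7 hydroxyl.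

**23 ⇒ 22 ⇒ 21 ⇒ 15 + 20.** After restoring the silyl group on the ring C oxygen, the same two cuts (C7–H, then O–C8) are applied to the erythro chain on ring B. Because the chains go on one after the other, the two phenols in 15 must differ: one free, one silylated. The forward steps need a chelation-controlled reduction for 7R next to 8S, a silyl ether that survives carbonate and hydride, and a desilylation that does not open ring A at C5.

**27 ⇒ 26 ⇒ 25 ⇒ 24 (+ 18) and 20 ⇒ 19 ⇒ 17 ⇒ 16 (+ 18).** In each electrophile the S–O bond, then the aryl–C7 bond, then the amide C–N bond are cut, ending at the enantiomeric hydroxy esters 24 and 16 and the common aryl donor 18. C8 and C8′ are opposite in configuration, so each is bought and not made. The forward steps must not racemise a centre α to a carbonyl: the addition of 18 must stop at the ketone, and the sulfonylation must leave the C–O bond untouched.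

**15 ⇒ 13 (through 14).** The O1–C2 bond of ring A is cut. C2 is the one ring carbon that oxidation alone can make electrophilic, and the cut removes the ring and the C2 stereocentre, leaving an open chain whose only reactive groups are the C5 hydroxyl and the ring B phenol. The forward step must oxidise ring B and not ring C, close the five-membered ring and not a spiro ring, set C2 trans to the C3 methyl, and stop before 15 is oxidised further.

**13 ⇒ 12 ⇒ 11.** First the O-benzyl bond on ring B is restored, so that ring B stays masked until just before the oxidation. Then the C3–H bond is cut to the 1,1-disubstituted alkene 11. The exocyclic methylene is preferred to the benzylidene isomer for two reasons: it has no E/Z problem, and for a 1,1-disubstituted alkene allylic strain places the carbinol arm over the face that leads to 3R. The forward steps need a hydrogenation steered by the C5 hydroxyl without double-bond migration, and a hydrogenolysis that spares the benzylic C5–O bond.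

**11 ⇒ 10 ⇒ 6 + 9 (⇐ 8 ⇐ 7).** The C3=CH2 bond is cut to a ketone, and the ketone is cut at C2–C3 into an N-methoxy-N-methylamide and a benzylic organomagnesium. This divides the chain into the half carrying ring C with both existing stereocentres and the achiral half carrying ring B. The forward steps need a base-free methylenation of an enolisable β-hydroxy ketone and a single addition of 9 with the hydroxyl unprotected.

**6 ⇒ 5 ⇒ 3 + 2 (⇐ 1).** The amide is traced to the imide, and the C4–C5 bond is cut in the aldol sense. This is the one C–C bond whose formation sets two stereocentres (C5 and C4, syn) under control of a recoverable auxiliary, and it reduces the problem to 3 and the aldehyde 2, made from 1 by silylation. The forward step needs a Z-enolate and full syn selectivity with an electron-rich, weakly electrophilic aldehyde. The silyl group on 2 is the triisopropylsilyl group, so that it still stands after the Grignard, hydride and carbonate steps.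

## Other disconnections considered

**Alternative 1:** The cut goes through the C3–CH3 and C4–CH3 bonds of ring A: both methyls are added to a preformed ring, the butenolide A2.
- *Forward key step.* Me2CuLi would add to A2 anti to the aryl group, and the enolate would be methylated with iodomethane anti to the new methyl, giving the all-trans lactone A1 in one flask. The lactone carbonyl would then become C5 by addition of a ring C aryl nucleophile and reduction of the lactol through its oxocarbenium ion; hydride entering anti to the neighbouring methyl would leave the aryl cis to it.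
- *In its favour.* Both methyl-bearing centres arise by 1,2-induction on a five-membered ring, which is more dependable than the acyclic directed hydrogenation of step 7; on this point the alternative is the better plan. The two aryl rings are differentiated by construction, which equals the chosen plan. The core would need about six steps against nine to reach 15, also a point for the alternative.
- *Against it here.* The C5–H of A2 is benzylic, γ to the carbonyl and on an electron-rich ring, so deprotonation by the basic cuprate to an aromatic furanolate would erase the only stereochemical information. A2 also needs its own enantioselective synthesis. The last ring centre is left to a Lewis-acid reduction of a doubly benzylic hemiketal, where ring A can open and C2 can epimerise.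
- *Comparison.* Mechanistically this is closed-shell enolate and oxocarbenium chemistry, so it avoids the over-oxidation risk of step 9. It makes no use of the para-phenol/C2 relationship and closes no ring in its key step.

**Alternative 2:** The cut removes O1–C5 and C2–C3 together: ring A is assembled from the donor–acceptor cyclopropane A4 and the aldehyde A5.
- *Forward key step.* With Sn(OTf)2 the aldehyde oxygen would open A4 at its benzylic carbon with inversion, and the malonate carbon would then close onto the oxocarbenium carbon, giving the 2,5-cis tetrahydrofuran A3.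
- *In its favour.* It is the most convergent of the plans, and the cis relationship of the two aryls follows from a stereospecific step; on convergence it is better than the chosen plan. The allyl and benzyl ethers differentiate rings B and C as well as the silyl/free-phenol pair does, which is an equal point.
- *Against it here.* C3 emerges as a quaternary malonate carbon that must be cut down to H and CH3 with the 2,3-trans arrangement: dealkoxycarbonylation, equilibration of the remaining ester, reduction and deoxygenation, about four extra steps. A4 with an alkoxyaryl donor ionises easily under the Lewis acid, so enantiopurity can leak through a ring-opened zwitterion. A 2,3-disubstituted cyclopropane diester is a less usual partner, and its asymmetric preparation is itself several steps.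
- *Comparison.* Structurally A3 sets three of the four ring centres at once, where the chosen plan sets them in three separate steps. In step economy the trimming of the diester makes it the longer route.

**Alternative 3:** The cut removes the two C7–O bonds: both benzylic hydroxyls are introduced last on the 7,7′-dideoxy bisphenol A7.
- *Forward key step.* A flavin-dependent 4-alkylphenol oxidase would dehydrogenate each terminal 4-hydroxy-3-methoxybenzyl group to an enzyme-bound p-quinone methide and add water from one face, giving A6 with both carbinols R. Methylation of the two phenols would then finish the target.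
- *In its favour.* Both carbinols of the target are R, so one face-selective catalyst fits exactly and would replace two separate diastereoselective reductions; in stereochemical economy this is better than the chosen plan. It belongs to the same quinone methide family as step 9, so mechanistically it is an equal.
- *Against it here.* The enzyme pocket is built for small 4-alkylphenols, and A7 offers it a chain with a bulky aryloxy group on the adjacent carbon. Loss of the C8 proton to a propenyl or enol ether product competes with hydration. The C8–O bonds of A7 would have to be made by substitution at unactivated secondary carbons, which is slower and more prone to elimination than the α-keto sulfonate used in steps 13 and 19. Ring A is not addressed at all.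
- *Comparison.* It saves two reductions but adds a methylation and a harder ether synthesis, so the step count is about equal, with much more uncertainty in the last step.

Key step: step 9

## Route

**Step 1**
Reactants: 1 vanillin
Product: 2 3-methoxy-4-(triisopropylsilyloxy)benzaldehyde
Conditions: TIPSCl, imidazole, DMF, rt
Reagents that add atoms: triisopropylsilyl chloride, CC(C)[Si](Cl)(C(C)C)C(C)C
Why: Imidazole-promoted silylation of the phenol. The triisopropylsilyl ether is chosen over a tert-butyldimethylsilyl ether because it should survive the Grignard steps and the carbonate alkylation of step 13, and as an ether it keeps ring C out of reach of the anode in step 9.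

**Step 2**
Reactants: 3 (R)-4-benzyl-3-propanoyloxazolidin-2-one; 2 3-methoxy-4-(triisopropylsilyloxy)benzaldehyde
Product: 5 (R)-4-benzyl-3-[(2R,3R)-3-hydroxy-3-(3-methoxy-4-triisopropylsilyloxyphenyl)-2-methylpropanoyl]oxazolidin-2-one, via Z-dibutylboron enolate 4 (not isolated)
Conditions: Bu2BOTf, iPr2NEt, CH2Cl2, 0 °C; then 2, −78 → 0 °C; H2O2, MeOH, pH 7 buffer
Reagents that add atoms: none
Why: Evans syn-aldol reaction: the Z-boron enolate 4 adds to 2 through a chair Zimmerman–Traxler transition state in which the benzyl group of the auxiliary shields one enolate face. This sets C5 (R) and C4 as the 2R,3R syn adduct; the peroxide work-up only cleaves the boron aldolate.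

**Step 3**
Reactants: 5 (R)-4-benzyl-3-[(2R,3R)-3-hydroxy-3-(3-methoxy-4-triisopropylsilyloxyphenyl)-2-methylpropanoyl]oxazolidin-2-one
Product: 6 (2R,3R)-3-hydroxy-N-methoxy-3-(3-methoxy-4-triisopropylsilyloxyphenyl)-N,2-dimethylpropanamide
Conditions: MeNH(OMe)·HCl, AlMe3, CH2Cl2, −20 → 0 °C
Reagents that add atoms: N,O-dimethylhydroxylamine hydrochloride, CNOC.Cl
Why: Weinreb transamidation with the aluminium amide formed in the flask; the free β-hydroxyl directs attack to the exocyclic carbonyl, the α-centre is not enolised and the auxiliary is released intact.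

**Step 4**
Reactants: 7 4-benzyloxy-3-methoxybenzyl alcohol
Product: 8 4-benzyloxy-3-methoxybenzyl chloride
Conditions: SOCl2, DMF (cat.), CH2Cl2, 0 °C
Reagents that add atoms: thionyl chloride, ClS(Cl)=O
Why: Chlorination of an electron-rich benzylic alcohol through its chlorosulfite; the aryl benzyl ether is inert.

**Step 5**
Reactants: 8 4-benzyloxy-3-methoxybenzyl chloride; 6 (2R,3R)-3-hydroxy-N-methoxy-3-(3-methoxy-4-triisopropylsilyloxyphenyl)-N,2-dimethylpropanamide
Product: 10 (3R,4R)-1-(4-benzyloxy-3-methoxyphenyl)-4-hydroxy-4-(3-methoxy-4-triisopropylsilyloxyphenyl)-3-methylbutan-2-one, via benzylic Grignard reagent 9 (not isolated)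
Conditions: 8, Mg, 2-MeTHF, 0 °C; 6, iPrMgCl (1.0 equiv), THF, −20 °C; then 9 (1.5 equiv), −20 → 0 °C; aq. NH4Cl
Reagents that add atoms: none
Why: Weinreb ketone synthesis: the hydroxyl is first masked as its magnesium alkoxide, then 9 adds once to give a chelated tetrahedral intermediate that releases ketone 10 only at work-up. Over-addition and base-induced retro-aldol cleavage are thereby avoided, and no stereocentre is touched.

**Step 6**
Reactants: 10 (3R,4R)-1-(4-benzyloxy-3-methoxyphenyl)-4-hydroxy-4-(3-methoxy-4-triisopropylsilyloxyphenyl)-3-methylbutan-2-one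
Product: 11 (1R,2S)-3-(4-benzyloxy-3-methoxybenzyl)-1-(3-methoxy-4-triisopropylsilyloxyphenyl)-2-methylbut-3-en-1-ol
Conditions: Cp2TiMe2 (3 equiv), toluene/THF, 65 °C, dark
Reagents that add atoms: dimethyltitanocene, C[Ti](C)(C1C=CC=C1)C1C=CC=C1
Why: Petasis methylenation: thermolysis of Cp2TiMe2 gives the titanium methylidene, which converts C=O into C=CH2 through an oxatitanacyclobutane. The reagent is not basic, so the benzylic ketone is not enolised, C4 is not epimerised and the β-hydroxy ketone is not cleaved; the hydroxyl only consumes one equivalent as a titanium alkoxide.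

**Step 7**
Reactants: 11 (1R,2S)-3-(4-benzyloxy-3-methoxybenzyl)-1-(3-methoxy-4-triisopropylsilyloxyphenyl)-2-methylbut-3-en-1-ol
Product: 12 (1R,2S,3R)-4-(4-benzyloxy-3-methoxyphenyl)-1-(3-methoxy-4-triisopropylsilyloxyphenyl)-2,3-dimethylbutan-1-ol
Conditions: [Rh(nbd)(dppb)]BF4 (5 mol %), H2 (60 atm), CH2Cl2, rt
Reagents that add atoms: none
Why: Hydroxyl-directed homogeneous hydrogenation: the cationic rhodium catalyst binds the C5 hydroxyl and the alkene, so H2 is delivered to the alkene face that carries the carbinol arm. In a 1,1-disubstituted alkene the allylic C4–H lies next to the larger C3 substituent (the arylmethyl group) to avoid A(1,2) strain, which places the arm over the face that gives 3R. High H2 pressure suppresses migration of the double bond into conjugation with ring B, which would reverse the sense.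

**Step 8**
Reactants: 12 (1R,2S,3R)-4-(4-benzyloxy-3-methoxyphenyl)-1-(3-methoxy-4-triisopropylsilyloxyphenyl)-2,3-dimethylbutan-1-ol
Product: 13 (1R,2S,3R)-4-(4-hydroxy-3-methoxyphenyl)-1-(3-methoxy-4-triisopropylsilyloxyphenyl)-2,3-dimethylbutan-1-ol
Conditions: H2 (1 atm), 10% Pd/C, EtOAc, rt
Reagents that add atoms: none
Why: Hydrogenolysis of the aryl benzyl ether in a neutral aprotic solvent; phenolic benzyl ethers are cleaved much faster than the secondary benzylic C5–O bond, and the silyl ether is untouched.

**Step 9**
Reactants: 13 (1R,2S,3R)-4-(4-hydroxy-3-methoxyphenyl)-1-(3-methoxy-4-triisopropylsilyloxyphenyl)-2,3-dimethylbutan-1-ol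
Product: 15 (2S,3S,4S,5R)-2-(4-hydroxy-3-methoxyphenyl)-5-(3-methoxy-4-triisopropylsilyloxyphenyl)-3,4-dimethyloxolane, via p-quinone methide 14 (not isolated)
Conditions: undivided cell, graphite anode, Pt cathode, constant current (about 2 mA cm−2, 2.0–2.2 F mol−1), 2,6-lutidine (2 equiv), 0.1 M LiClO4, MeCN/CH2Cl2, 0 °C, about 5 mM
Reagents that add atoms: none
Why: At the carbon anode the ring B phenol, hydrogen-bonded to 2,6-lutidine as proton shuttle, gives up two electrons together with its O–H and one C2–H proton, so that p-quinone methide 14 forms with C2 as its exocyclic electrophilic carbon. The C5 hydroxyl then adds to C2 in a 5-exo-trig conjugate (1,6-) addition that forms the O1–C2 bond, closes ring A and restores the phenol. The closest known reaction type is the anodic (or Ag2O- or quinone-mediated) benzylic oxidation of 4-alkylphenols through p-quinone methides with capture by an oxygen nucleophile, the closure assumed for the biosynthesis of tetrahydrofuran lignans. The new centre C2 is set by the substrate: in the envelope transition state the quinonoid ring takes the pseudo-equatorial site trans to the C3 methyl, and because the product phenol can reopen to 14 the more stable 2,3-trans isomer (2S) is also the equilibrium product; C3, C4 and C5 are not involved. Chemoselectivity rests on the substrate: only ring B is a free phenol, the silyl ether of ring C is oxidised at a clearly higher potential, and the C5 carbinol sits on that protected ring. A medium free of other nucleophiles (no methanol) leaves the tethered hydroxyl as the only trap, high dilution disfavours coupling of phenoxyl radicals, and the charge is held near two faradays per mole because 15 is itself an oxidisable 4-alkylphenol.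

**Step 10**
Reactants: 16 methyl (R)-lactate
Product: 17 (R)-2-hydroxy-1-(pyrrolidin-1-yl)propan-1-one
Conditions: pyrrolidine (neat, 3 equiv), 45 °C
Reagents that add atoms: pyrrolidine, C1CCNC1
Why: Aminolysis of the α-hydroxy ester by the neat secondary amine; the stereocentre is not enolised under these conditions.

**Step 11**
Reactants: 17 (R)-2-hydroxy-1-(pyrrolidin-1-yl)propan-1-one; 18 3,4-dimethoxyphenylmagnesium bromide
Product: 19 (R)-1-(3,4-dimethoxyphenyl)-2-hydroxypropan-1-one
Conditions: iPrMgCl (1.0 equiv), THF, −20 °C; then 18 (1.5 equiv), 0 °C → rt; aq. NH4Cl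
Reagents that add atoms: none
Why: Grignard acylation of the amide: after deprotonation of the hydroxyl, 18 adds once to the alkoxide-chelated amide, and the magnesium hemiaminal gives the ketone only at work-up. The C8 centre carries an alkoxide during the reaction and should keep its configuration.

**Step 12**
Reactants: 19 (R)-1-(3,4-dimethoxyphenyl)-2-hydroxypropan-1-one
Product: 20 (R)-1-(3,4-dimethoxyphenyl)-1-oxopropan-2-yl 4-methylbenzenesulfonate
Conditions: TsCl, Et3N, DMAP (cat.), CH2Cl2, 0 °C
Reagents that add atoms: 4-methylbenzenesulfonyl chloride, Cc1ccc(cc1)S(=O)(=O)Cl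
Why: O-Sulfonylation; the C–O bond at the stereocentre is not broken, so the R configuration is kept and the hydroxyl becomes a leaving group activated by the adjacent ketone.

**Step 13**
Reactants: 15 (2S,3S,4S,5R)-2-(4-hydroxy-3-methoxyphenyl)-5-(3-methoxy-4-triisopropylsilyloxyphenyl)-3,4-dimethyloxolane; 20 (R)-1-(3,4-dimethoxyphenyl)-1-oxopropan-2-yl 4-methylbenzenesulfonate
Product: 21 (S)-1-(3,4-dimethoxyphenyl)-2-{2-methoxy-4-[(2S,3S,4S,5R)-5-(3-methoxy-4-triisopropylsilyloxyphenyl)-3,4-dimethyloxolan-2-yl]phenoxy}propan-1-one
Conditions: K2CO3, DMF, rt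
Reagents that add atoms: none
Why: Williamson-type SN2 etherification: the phenoxide of 15 displaces the α-keto tosylate with inversion, giving 8S. The mild carbonate keeps enolisation of tosylate and product low, and the triisopropylsilyl ether of ring C should survive.

**Step 14**
Reactants: 21 (S)-1-(3,4-dimethoxyphenyl)-2-{2-methoxy-4-[(2S,3S,4S,5R)-5-(3-methoxy-4-triisopropylsilyloxyphenyl)-3,4-dimethyloxolan-2-yl]phenoxy}propan-1-one
Product: 22 (1R,2S)-1-(3,4-dimethoxyphenyl)-2-{2-methoxy-4-[(2S,3S,4S,5R)-5-(3-methoxy-4-triisopropylsilyloxyphenyl)-3,4-dimethyloxolan-2-yl]phenoxy}propan-1-ol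
Conditions: Zn(BH4)2, Et2O, −30 → 0 °C; aq. NH4Cl
Reagents that add atoms: none
Why: Chelation-controlled (Cram-chelate) reduction: zinc ties the carbonyl oxygen to the ether oxygen of the 2-methoxyphenoxy group, and hydride enters from the side of the C8 hydrogen, which gives the erythro (7R,8S) alcohol.

**Step 15**
Reactants: 22 (1R,2S)-1-(3,4-dimethoxyphenyl)-2-{2-methoxy-4-[(2S,3S,4S,5R)-5-(3-methoxy-4-triisopropylsilyloxyphenyl)-3,4-dimethyloxolan-2-yl]phenoxy}propan-1-ol
Product: 23 (1R,2S)-1-(3,4-dimethoxyphenyl)-2-{4-[(2S,3S,4S,5R)-5-(4-hydroxy-3-methoxyphenyl)-3,4-dimethyloxolan-2-yl]-2-methoxyphenoxy}propan-1-ol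
Conditions: Bu4NF, AcOH (1:1), THF, 0 °C
Reagents that add atoms: none
Why: Fluoride-induced cleavage of the aryl silyl ether; buffering with AcOH keeps the liberated phenoxide from opening ring A at C5 by a retro-oxa-Michael reaction.

**Step 16**
Reactants: 24 methyl (S)-lactate
Product: 25 (S)-2-hydroxy-1-(pyrrolidin-1-yl)propan-1-one
Conditions: pyrrolidine (neat, 3 equiv), 45 °C
Reagents that add atoms: pyrrolidine, C1CCNC1
Why: Aminolysis as in step 10, without enolisation of the stereocentre.

**Step 17**
Reactants: 25 (S)-2-hydroxy-1-(pyrrolidin-1-yl)propan-1-one; 18 3,4-dimethoxyphenylmagnesium bromide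
Product: 26 (S)-1-(3,4-dimethoxyphenyl)-2-hydroxypropan-1-one
Conditions: iPrMgCl (1.0 equiv), THF, −20 °C; then 18 (1.5 equiv), 0 °C → rt; aq. NH4Cl
Reagents that add atoms: none
Why: Grignard acylation of the alkoxide-chelated amide as in step 11; the ketone appears only at work-up.

**Step 18**
Reactants: 26 (S)-1-(3,4-dimethoxyphenyl)-2-hydroxypropan-1-one
Product: 27 (S)-1-(3,4-dimethoxyphenyl)-1-oxopropan-2-yl 4-methylbenzenesulfonate
Conditions: TsCl, Et3N, DMAP (cat.), CH2Cl2, 0 °C
Reagents that add atoms: 4-methylbenzenesulfonyl chloride, Cc1ccc(cc1)S(=O)(=O)Cl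
Why: O-Sulfonylation with retention, as in step 12.

**Step 19**
Reactants: 23 (1R,2S)-1-(3,4-dimethoxyphenyl)-2-{4-[(2S,3S,4S,5R)-5-(4-hydroxy-3-methoxyphenyl)-3,4-dimethyloxolan-2-yl]-2-methoxyphenoxy}propan-1-ol; 27 (S)-1-(3,4-dimethoxyphenyl)-1-oxopropan-2-yl 4-methylbenzenesulfonate
Product: 28 (R)-1-(3,4-dimethoxyphenyl)-2-{4-[(2R,3S,4S,5S)-5-(4-{[(1R,2S)-1-(3,4-dimethoxyphenyl)-1-hydroxypropan-2-yl]oxy}-3-methoxyphenyl)-3,4-dimethyloxolan-2-yl]-2-methoxyphenoxy}propan-1-one
Conditions: K2CO3, DMF, rt
Reagents that add atoms: none
Why: SN2 etherification as in step 13, with inversion giving 8′R; the secondary C7 hydroxyl is not alkylated under carbonate conditions.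

**Step 20**
Reactants: 28 (R)-1-(3,4-dimethoxyphenyl)-2-{4-[(2R,3S,4S,5S)-5-(4-{[(1R,2S)-1-(3,4-dimethoxyphenyl)-1-hydroxypropan-2-yl]oxy}-3-methoxyphenyl)-3,4-dimethyloxolan-2-yl]-2-methoxyphenoxy}propan-1-one
Product: 29 (1R,2R)-1-(3,4-dimethoxyphenyl)-2-{4-[(2R,3S,4S,5S)-5-(4-{[(1R,2S)-1-(3,4-dimethoxyphenyl)-1-hydroxypropan-2-yl]oxy}-3-methoxyphenyl)-3,4-dimethyloxolan-2-yl]-2-methoxyphenoxy}propan-1-ol (CNP0116650.9)
Conditions: Bu4NBH4, CH2Cl2/MeOH (9:1), −40 → 0 °C
Reagents that add atoms: none
Why: Ketone reduction without a chelating cation: with Bu4N+ as counter-ion the polar Felkin–Anh model applies (aryloxy group anti to the incoming hydride, attack past the C8′ hydrogen), which gives the threo (7′R,8′R) alcohol and completes 29.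

## Compound list

1 | vanillin (4-hydroxy-3-methoxybenzaldehyde) | COc1cc(C=O)ccc1O | starting material
2 | 3-methoxy-4-(triisopropylsilyloxy)benzaldehyde | COc1cc(C=O)ccc1O[Si](C(C)C)(C(C)C)C(C)C | intermediate
3 | (R)-4-benzyl-3-propanoyloxazolidin-2-one | CCC(=O)N1[C@H](Cc2ccccc2)COC1=O | starting material
4 | (R)-4-benzyl-3-[(Z)-1-(dibutylboranyloxy)prop-1-en-1-yl]oxazolidin-2-one | C/C=C(\OB(CCCC)CCCC)N1[C@H](Cc2ccccc2)COC1=O | intermediate (not isolated)
5 | (R)-4-benzyl-3-[(2R,3R)-3-hydroxy-3-(3-methoxy-4-triisopropylsilyloxyphenyl)-2-methylpropanoyl]oxazolidin-2-one | O=C(N1[C@H](Cc2ccccc2)COC1=O)[C@H](C)[C@@H](O)c1ccc(O[Si](C(C)C)(C(C)C)C(C)C)c(OC)c1 | intermediate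
6 | (2R,3R)-3-hydroxy-N-methoxy-3-(3-methoxy-4-triisopropylsilyloxyphenyl)-N,2-dimethylpropanamide | CON(C)C(=O)[C@H](C)[C@@H](O)c1ccc(O[Si](C(C)C)(C(C)C)C(C)C)c(OC)c1 | intermediate
7 | 4-benzyloxy-3-methoxybenzyl alcohol | COc1cc(CO)ccc1OCc1ccccc1 | starting material
8 | 4-benzyloxy-3-methoxybenzyl chloride | COc1cc(CCl)ccc1OCc1ccccc1 | intermediate
9 | (4-benzyloxy-3-methoxybenzyl)magnesium chloride | COc1cc(C[Mg]Cl)ccc1OCc1ccccc1 | intermediate (not isolated)
10 | (3R,4R)-1-(4-benzyloxy-3-methoxyphenyl)-4-hydroxy-4-(3-methoxy-4-triisopropylsilyloxyphenyl)-3-methylbutan-2-one | O=C(Cc1ccc(OCc2ccccc2)c(OC)c1)[C@H](C)[C@@H](O)c1ccc(O[Si](C(C)C)(C(C)C)C(C)C)c(OC)c1 | intermediate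
11 | (1R,2S)-3-(4-benzyloxy-3-methoxybenzyl)-1-(3-methoxy-4-triisopropylsilyloxyphenyl)-2-methylbut-3-en-1-ol | C=C(Cc1ccc(OCc2ccccc2)c(OC)c1)[C@H](C)[C@@H](O)c1ccc(O[Si](C(C)C)(C(C)C)C(C)C)c(OC)c1 | intermediate
12 | (1R,2S,3R)-4-(4-benzyloxy-3-methoxyphenyl)-1-(3-methoxy-4-triisopropylsilyloxyphenyl)-2,3-dimethylbutan-1-ol | O[C@@H](c1ccc(O[Si](C(C)C)(C(C)C)C(C)C)c(OC)c1)[C@@H](C)[C@@H](Cc1ccc(OCc2ccccc2)c(OC)c1)C | intermediate
13 | (1R,2S,3R)-4-(4-hydroxy-3-methoxyphenyl)-1-(3-methoxy-4-triisopropylsilyloxyphenyl)-2,3-dimethylbutan-1-ol (precursor of the key step) | O[C@@H](c1ccc(O[Si](C(C)C)(C(C)C)C(C)C)c(OC)c1)[C@@H](C)[C@@H](Cc1ccc(O)c(OC)c1)C | intermediate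
14 | 4-[(2R,3S,4R)-4-hydroxy-4-(3-methoxy-4-triisopropylsilyloxyphenyl)-2,3-dimethylbutylidene]-2-methoxycyclohexa-2,5-dien-1-one (p-quinone methide, alkylidene geometry not defined) | O[C@@H](c1ccc(O[Si](C(C)C)(C(C)C)C(C)C)c(OC)c1)[C@@H](C)[C@@H](C=C1C=CC(=O)C(OC)=C1)C | intermediate (not isolated)
15 | (2S,3S,4S,5R)-2-(4-hydroxy-3-methoxyphenyl)-5-(3-methoxy-4-triisopropylsilyloxyphenyl)-3,4-dimethyloxolane (product of the key step) | Oc1ccc([C@H]2O[C@@H](c3ccc(O[Si](C(C)C)(C(C)C)C(C)C)c(OC)c3)[C@@H](C)[C@@H]2C)cc1OC | intermediate
16 | methyl (R)-lactate | C[C@@H](O)C(=O)OC | starting material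
17 | (R)-2-hydroxy-1-(pyrrolidin-1-yl)propan-1-one | C[C@@H](O)C(=O)N1CCCC1 | intermediate
18 | 3,4-dimethoxyphenylmagnesium bromide | COc1ccc([Mg]Br)cc1OC | starting material
19 | (R)-1-(3,4-dimethoxyphenyl)-2-hydroxypropan-1-one | C[C@@H](O)C(=O)c1ccc(OC)c(OC)c1 | intermediate
20 | (R)-1-(3,4-dimethoxyphenyl)-1-oxopropan-2-yl 4-methylbenzenesulfonate | C[C@@H](OS(=O)(=O)c1ccc(C)cc1)C(=O)c1ccc(OC)c(OC)c1 | intermediate
21 | (S)-1-(3,4-dimethoxyphenyl)-2-{2-methoxy-4-[(2S,3S,4S,5R)-5-(3-methoxy-4-triisopropylsilyloxyphenyl)-3,4-dimethyloxolan-2-yl]phenoxy}propan-1-one | COc1ccc(C(=O)[C@H](C)Oc2ccc([C@H]3O[C@@H](c4ccc(O[Si](C(C)C)(C(C)C)C(C)C)c(OC)c4)[C@@H](C)[C@@H]3C)cc2OC)cc1OC | intermediate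
22 | (1R,2S)-1-(3,4-dimethoxyphenyl)-2-{2-methoxy-4-[(2S,3S,4S,5R)-5-(3-methoxy-4-triisopropylsilyloxyphenyl)-3,4-dimethyloxolan-2-yl]phenoxy}propan-1-ol | COc1ccc([C@@H](O)[C@H](C)Oc2ccc([C@H]3O[C@@H](c4ccc(O[Si](C(C)C)(C(C)C)C(C)C)c(OC)c4)[C@@H](C)[C@@H]3C)cc2OC)cc1OC | intermediate
23 | (1R,2S)-1-(3,4-dimethoxyphenyl)-2-{4-[(2S,3S,4S,5R)-5-(4-hydroxy-3-methoxyphenyl)-3,4-dimethyloxolan-2-yl]-2-methoxyphenoxy}propan-1-ol | COc1ccc([C@@H](O)[C@H](C)Oc2ccc([C@H]3O[C@@H](c4ccc(O)c(OC)c4)[C@@H](C)[C@@H]3C)cc2OC)cc1OC | intermediate
24 | methyl (S)-lactate | C[C@H](O)C(=O)OC | starting material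
25 | (S)-2-hydroxy-1-(pyrrolidin-1-yl)propan-1-one | C[C@H](O)C(=O)N1CCCC1 | intermediate
26 | (S)-1-(3,4-dimethoxyphenyl)-2-hydroxypropan-1-one | C[C@H](O)C(=O)c1ccc(OC)c(OC)c1 | intermediate
27 | (S)-1-(3,4-dimethoxyphenyl)-1-oxopropan-2-yl 4-methylbenzenesulfonate | C[C@H](OS(=O)(=O)c1ccc(C)cc1)C(=O)c1ccc(OC)c(OC)c1 | intermediate
28 | (R)-1-(3,4-dimethoxyphenyl)-2-{4-[(2R,3S,4S,5S)-5-(4-{[(1R,2S)-1-(3,4-dimethoxyphenyl)-1-hydroxypropan-2-yl]oxy}-3-methoxyphenyl)-3,4-dimethyloxolan-2-yl]-2-methoxyphenoxy}propan-1-one (the target with C7′ as ketone) | COc1ccc([C@@H](O)[C@H](C)Oc2ccc([C@H]3O[C@@H](c4ccc(O[C@H](C)C(=O)c5ccc(OC)c(OC)c5)c(OC)c4)[C@@H](C)[C@@H]3C)cc2OC)cc1OC | intermediate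
29 | (1R,2R)-1-(3,4-dimethoxyphenyl)-2-{4-[(2R,3S,4S,5S)-5-(4-{[(1R,2S)-1-(3,4-dimethoxyphenyl)-1-hydroxypropan-2-yl]oxy}-3-methoxyphenyl)-3,4-dimethyloxolan-2-yl]-2-methoxyphenoxy}propan-1-ol (CNP0116650.9) | COc1ccc([C@@H](O)[C@H](C)Oc2ccc([C@H]3O[C@@H](c4ccc(O[C@H](C)[C@H](O)c5ccc(OC)c(OC)c5)c(OC)c4)[C@@H](C)[C@@H]3C)cc2OC)cc1OC | target

## Step count and least certain steps

Total: 20 steps. Longest linear sequence: 13 steps from vanillin (steps 1, 2, 3, 5, 6, 7, 8, 9, 13, 14, 15, 19, 20). Steps 4, 10–12 and 16–18 are side branches.

**Step 9 (key step).** The most likely failure is over-oxidation: product 15 is still a 4-alkylphenol with a benzylic C2–H and could be oxidised again to a ring-opened aryl ketone. Coupling of phenoxyl radicals at the free ortho position and attack of the hydroxyl at the ipso carbon (spirodienone formation) may also compete with loss of the C2 proton. The fallback sets out from 12 and comes back at 15. The benzyl ether 12 would be treated with 2,3-dichloro-5,6-dicyano-1,4-benzoquinone in CH2Cl2 at 0 °C, a closed-shell hydride abstraction from the 4-alkoxybenzylic CH2 with capture of the cation by the C5 hydroxyl. This should give (2S,3S,4S,5R)-2-(4-benzyloxy-3-methoxyphenyl)-5-(3-methoxy-4-triisopropylsilyloxyphenyl)-3,4-dimethyloxolane F1, with no free phenol present. Brief hydrogenolysis of F1 (H2, 10% Pd/C, EtOAc) would then uncover the phenol of 15.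

**Step 7.** The risk is poor facial selectivity, or selectivity for the 3S epimer, if the conformer with the allylic C4–H eclipsing the double bond outweighs the one assumed; migration of the double bond during hydrogenation would have the same effect. The fallback sets out from 11 and comes back at 12. It uses the fact that the isomeric trisubstituted alkene should present the opposite face in the same chelate. Alkene 11 would be isomerised with RuHCl(CO)(PPh3)3 (cat.) in toluene at 80 °C into conjugation with ring B, giving (1R,2S,3E)-4-(4-benzyloxy-3-methoxyphenyl)-1-(3-methoxy-4-triisopropylsilyloxyphenyl)-2,3-dimethylbut-3-en-1-ol F2. F2 would then be hydrogenated under hydroxyl direction with [Ir(cod)(PCy3)(py)]PF6 and H2 in CH2Cl2. Whichever conformational preference governs 11, it should lead to the other C3 configuration from F2.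

**Step 5.** Formation of the electron-rich benzylic Grignard reagent may suffer from Wurtz homocoupling, and the basic reagent may enolise the product or deprotonate and not add. The fallback sets out from 5 and comes back at 10. The auxiliary of 5 would be displaced with LiSEt (EtSH, n-BuLi, THF, 0 °C) to give S-ethyl (2R,3R)-3-hydroxy-3-(3-methoxy-4-triisopropylsilyloxyphenyl)-2-methylpropanethioate F3. Chloride 8 would be converted with Zn dust and LiCl in THF into (4-benzyloxy-3-methoxybenzyl)zinc chloride F4. A Fukuyama coupling of F3 with F4 and PdCl2(PPh3)2 (cat.) should then give ketone 10 under non-basic conditions.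

**Step 14.** The aryloxy oxygen is a weak donor, so chelation may be incomplete and erythro selectivity low. The fallback sets out from 21 and comes back at 22. Substrate control would be replaced by reagent control, a Corey–Bakshi–Shibata reduction with (R)-2-methyl-CBS-oxazaborolidine (cat.) and BH3·SMe2 in THF at −20 °C. With the aryl group as the larger ketone substituent, the R catalyst is expected to give the 7R carbinol. No new compound is formed on the way.

**Step 20.** Residual coordination, or a small intrinsic Felkin–Anh preference, may erode the threo selectivity. The fallback sets out from 28 and comes back at 29. It is the same catalyst-controlled reduction with (R)-2-methyl-CBS-oxazaborolidine and BH3·SMe2, because C7′ is also R. No new compound is formed on the way.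

## Further compounds

F1 | step 9 | (2S,3S,4S,5R)-2-(4-benzyloxy-3-methoxyphenyl)-5-(3-methoxy-4-triisopropylsilyloxyphenyl)-3,4-dimethyloxolane | c1ccccc1COc1ccc([C@H]2O[C@@H](c3ccc(O[Si](C(C)C)(C(C)C)C(C)C)c(OC)c3)[C@@H](C)[C@@H]2C)cc1OC
F2 | step 7 | (1R,2S,3E)-4-(4-benzyloxy-3-methoxyphenyl)-1-(3-methoxy-4-triisopropylsilyloxyphenyl)-2,3-dimethylbut-3-en-1-ol | C/C(=C\c1ccc(OCc2ccccc2)c(OC)c1)[C@H](C)[C@@H](O)c1ccc(O[Si](C(C)C)(C(C)C)C(C)C)c(OC)c1
F3 | step 5 | S-ethyl (2R,3R)-3-hydroxy-3-(3-methoxy-4-triisopropylsilyloxyphenyl)-2-methylpropanethioate | CCSC(=O)[C@H](C)[C@@H](O)c1ccc(O[Si](C(C)C)(C(C)C)C(C)C)c(OC)c1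
F4 | step 5 | (4-benzyloxy-3-methoxybenzyl)zinc chloride | COc1cc(C[Zn]Cl)ccc1OCc1ccccc1
F0 | step 14 | none | none
F0 | step 20 | none | none
A1 | alternative 1 | (3S,4S,5S)-5-(4-benzyloxy-3-methoxyphenyl)-3,4-dimethyldihydrofuran-2(3H)-one | c1ccccc1COc2ccc([C@H]3OC(=O)[C@@H](C)[C@@H]3C)cc2OC
A2 | alternative 1 | (S)-5-(4-benzyloxy-3-methoxyphenyl)furan-2(5H)-one | c1ccccc1COc2ccc([C@H]3OC(=O)C=C3)cc2OC
A3 | alternative 2 | dimethyl (2R,4S,5R)-5-(4-allyloxy-3-methoxyphenyl)-2-(4-benzyloxy-3-methoxyphenyl)-4-methyltetrahydrofuran-3,3-dicarboxylate | c1ccccc1COc2ccc([C@H]3O[C@@H](c4ccc(OCC=C)c(OC)c4)[C@@H](C)C3(C(=O)OC)C(=O)OC)cc2OC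
A4 | alternative 2 | dimethyl (2S,3R)-2-(4-allyloxy-3-methoxyphenyl)-3-methylcyclopropane-1,1-dicarboxylate | COC(=O)C1(C(=O)OC)[C@H](c2ccc(OCC=C)c(OC)c2)[C@H]1C
A5 | alternative 2 | 4-benzyloxy-3-methoxybenzaldehyde | COc1cc(C=O)ccc1OCc1ccccc1
A6 | alternative 3 | 4-[(1R,2S)-1-hydroxy-2-{4-[(2S,3S,4S,5R)-5-(4-{[(1R,2R)-1-hydroxy-1-(4-hydroxy-3-methoxyphenyl)propan-2-yl]oxy}-3-methoxyphenyl)-3,4-dimethyloxolan-2-yl]-2-methoxyphenoxy}propyl]-2-methoxyphenol | Oc1ccc([C@@H](O)[C@H](C)Oc2ccc([C@H]3O[C@@H](c4ccc(O[C@H](C)[C@H](O)c5ccc(O)c(OC)c5)c(OC)c4)[C@@H](C)[C@@H]3C)cc2OC)cc1OC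
A7 | alternative 3 | 4-[(2S)-2-{4-[(2S,3S,4S,5R)-5-(4-{[(2R)-1-(4-hydroxy-3-methoxyphenyl)propan-2-yl]oxy}-3-methoxyphenyl)-3,4-dimethyloxolan-2-yl]-2-methoxyphenoxy}propyl]-2-methoxyphenol | Oc1ccc(C[C@H](C)Oc2ccc([C@H]3O[C@@H](c4ccc(O[C@H](C)Cc5ccc(O)c(OC)c5)c(OC)c4)[C@@H](C)[C@@H]3C)cc2OC)cc1OC
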